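The target readings in the red flask have fallen since 3.00 d, and the question is whether any step taken now still buys more of it.

| flask | substrate | partner | protic impurity | initiator | temperature | remark | time |
|---|---|---|---|---|---|---|---|
| red | 33 mM | 1.2 equiv | 9.9 mM | 0.7 mol% | 80 °C | the very flask that is asked about, followed so far |  |
| grey | 33 mM | 1.2 equiv | 9.9 mM | 0.7 mol% | 86 °C | run made earlier |  |
| flask | 33 mM | 1.20 equiv | 9.90 mM | 0.7 mol% | 80 °C |  | 8.0 d |

| run | time / d | target / % |
|---|---|---|
| red | 1.67 | 26.3 |
| red | 3.00 | 32.1 |
| red | 5.00 | 31.2 |
| red | 6.00 | 30.7 |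
| red | 8.00 | 28.6 |
| grey | 1.67 | 30.7 |
| grey | 3.00 | 29.6 |
| grey | 5.00 | 25.2 |
| grey | 6.00 | 22.9 |
| grey | 8.00 | 18.2 |

(scatter of a reading: 0.5 percentage points)

- north-east: at 8.0 d take out 90 % of the target then present, then wait 4.0 d
- south: at 8.0 d add partner, 100 % of the amount charged, then wait 4.0 d
- east: change nothing and wait 4.0 d more
- west: at 8.0 d raise the temperature by 10 K, then wait 4.0 d

- target that was removed still counts
- additions bring no volume worth counting

- target, in percent of the substrate first charged, at 8.0 d
- what to do for the largest gain in target; "none" if nothing gains more than 2 percentage points (north-east / south / east / west / none)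
- target present, with what was taken out counted in, in percent of the substrate first charged, after south
- target present, with what was taken out counted in, in percent of the substrate first charged, after west

Turned round, the question is this: for an answer other than "none", the red flask must still gain more than 2 percentage points. Its net rise was 0.157 d⁻¹ of the charge up to 1.67 d, then 0.0436 d⁻¹ up to 3.00 d. Read from the midpoints of those spans, the rise halves every 0.810 d, a rough reading. If that halving goes on past 8.0 d, the sum still to come is 0.04 points. This is the feed tail: the target still to be made after the moment of acting.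

The tail stands far below the 2 points that an option must gain, so this reckoning says "none". Meanwhile the late red readings slide, by 3.5 points over 4.0 d at their pace. The present target is taken as the last reading, 28.6 %.

The forecast gave 29 %, none as best, 25 % after south and 11 % after west, holding that “Extra partner probably restarts nothing”.

The flask gives 28.1 %, none as best, 23.7 % after south and 18.7 % after west.

    initiator → 2 initiating radical (k = 0.0280 h⁻¹, Ea = 106 kJ mol⁻¹)
    substrate + initiating radical → capped initiator + first chain carrier (k = 1.10 × 10⁵ M⁻¹ s⁻¹, Ea = 8.00 kJ mol⁻¹)
    partner + first chain carrier → target + second chain carrier (k = 7.10 × 10⁶ M⁻¹ h⁻¹, Ea = 45.0 kJ mol⁻¹)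
    substrate + second chain carrier → by-product + first chain carrier (k = 4.80 × 10⁶ M⁻¹ h⁻¹, Ea = 48.0 kJ mol⁻¹)
    first chain carrier → ended carrier (k = 780 h⁻¹, Ea = 96.0 kJ mol⁻¹)
    2 first chain carrier → ended chains A (k = 2.80 × 10⁸ M⁻¹ s⁻¹, Ea = 11.0 kJ mol⁻¹)
    2 second chain carrier → ended chains B (k = 1.40 × 10⁸ M⁻¹ s⁻¹, Ea = 11.0 kJ mol⁻¹)
    substrate + target → side product (k = 0.320 M⁻¹ h⁻¹, Ea = 89.0 kJ mol⁻¹)
    partner + protic impurity → quenched reagent (k = 0.220 M⁻¹ h⁻¹, Ea = 85.0 kJ mol⁻¹)
    (constants at 80 °C)

West is where the forecast parts from the flask, by 7.7 points. Taking out 90 % changed the target by −0.05 points, less than 2 points, while waiting changed it by −4.8 points. The neighbouring flask holds 2.8 mol% of initiator. Its substrate times second chain carrier at 8.00 d stands at 0.585 times the flask's, so the flask's tail of 0.04 points, carried over by that factor with red's halving time assumed, comes to 0.023 points, an estimate, less than 2 points. Initiator stands in that neighbouring flask at 0.46 % of its charge, as in the flask, and the neighbour's target stands at 56.8 %.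

The readings are simulated from invented constants; noise was put on by code.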